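The earlier runs and the new flask were computed with made-up constants; noise was put on by code.

Slowness costs a flask something when D has somewhere to go while it waits, so before I trust a slow addition I ask whether D has a way out that does not care about concentration.

| setting | violet | grey | ochre | blue | south-east | east | north | north-west |
|---|---|---|---|---|---|---|---|---|
| D | 0.043 M | 0.043 M | 0.043 M | 0.021 M | 0.043 M (fed, over 6.0 min) | 0.043 M | 0.043 M | 0.043 M |
| E | 1 equiv | 0.50 equiv | 0.75 equiv | 1 equiv | 1.00 equiv | 1.00 equiv (fed, over 6.0 min) | 1.00 equiv (in portions, 3, over 6.0 min) | 1.00 equiv |
| remark | run made earlier | run made earlier | run made earlier | run made earlier | all else is in the flask from the start; the feed brings no volume worth counting | all else is in the flask from the start; the feed brings no volume worth counting | first portion at the start, last at 6.0 min | everything together at the start |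
| time |  |  |  |  | 15 min | 15 min | 15 min | 15 min |

- violet (time / min: Z / %): 0.500: 14.6; 1.33: 25.1; 2.50: 30.8; 4.00: 35.7; 5.00: 36.8; 8.00: 38.1; 10.0: 39.2
- grey (time / min: Z / %): 1.33: 15.1; 2.50: 19.7; 4.00: 22.1; 5.00: 23.5; 6.00: 24.2; 8.00: 26.0; 10.0: 26.8
- ochre (time / min: Z / %): 1.33: 20.5; 2.50: 25.4; 4.00: 29.2; 5.00: 31.1; 6.00: 32.0; 8.00: 32.7; 10.0: 33.9
- blue (time / min: Z / %): 2.00: 20.3; 4.00: 27.2; 5.00: 28.8; 8.00: 32.2; 10.0: 33.3

(readings scatter by 0.5 percentage points)



- which flask leads in amount of Z, in percent of the D charged ("all alike" within 1.5 percentage points) (south-east / east / north / north-west / all alike)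
- how much Z is there at the end, in percent of the D charged: south-east
- how much Z is there at the end, in percent of the D charged: east
- how much Z is there at the end, in percent of the D charged: north
- how much Z is there at the end, in percent of the D charged: north-west

I can get the late blue reading in two ways. If D and E went by steps of two molecules each, then at half the concentration, blue at 10.0 min ought to read what violet read at 5.00 min, namely 36.8%. The other way is to look, and blue reads 33.3%. The two part by 3.5 percentage points against a scatter of 0.5 points per reading, and the pair at 8.00 min and 4.00 min parts too, 32.2% against 35.7%. So the stretching law is the one that cheats, and I add a first-order loss of D, running at k_D · c_D. Violet holds 25.1% of its 36.8% by 1.33 min, so I take that as the typical moment Z forms, and blue forms it about that much later: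

k_D = ln(36.8% / 33.3%) / 1.33 min = 0.0751 min⁻¹

In east and in north, E arrives on average 3.00 min late, so I discount by the share of D that survives the wait:

S = exp(−k_D · t_f / 2) = 79.8%

North-west is violet's recipe, and violet read 39.2% at 10.0 min. Discounted, that gives east about 31.3%, and a low c_E may add a little back, so my reckoning puts north-west first.

The forecast puts east first, with 56% there, 54.5% in north, 41% in north-west and 26% in south-east, on the ground that “Feeding E keeps E low, so selectivity improves”. For east, it stands 25 points above my figure.

The flask gives north-west the lead with 39.8%, then north 35.2%, east 33.8% and south-east 21.8%.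

    2 E → Q (k = 0.170 M⁻¹ s⁻¹)
    D + E → Z (k = 0.160 M⁻¹ s⁻¹)
    2 D → G (k = 0.0160 M⁻¹ s⁻¹)
    D → X (k = 0.00180 s⁻¹)

East ends with X at 44.3% against 40.9% in north-west. East over north-west is 84.9%, where S gave 79.8%.

The neighbour is south-east itself, read at 6.0 min as its feed ends. Its D also goes to Z and G, so S does not apply here, and I put the mean c_D of 0.0139 M over those 6.0 min into the first-order loss:

X = k_D · mean c_D · t / c_D,charged = 14.6%

The computed flask holds 20.9% of X, more than this reckoning with k_D gives.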